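The numbers of this flask are invented; the flask was simulated.

**Late times.** At late times target keeps a way out that needs no coupling partner: the return of step 2 to substrate and coupling partner. The set-ups below differ in when target is made, and so in how long it stands exposed to that return.

common to all: capture agent 3.00 mM
- amber: substrate 0.010 M; coupling partner 0.0200 M; a single well-mixed tank run continuously and read at steady state, 8.0 min in it on average
- red: substrate 0.010 M (fed, over 8.00 min); coupling partner 0.0200 M; all but substrate at the start; substrate goes in evenly over 8.00 min, the run ends at 8.0 min; time 8.0 min
- blue: substrate 0.010 M; coupling partner 0.0200 M; everything together in a closed stirred flask, run for 8.0 min; time 8.0 min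
- ochre: substrate 0.010 M; coupling partner 0.0200 M (fed, over 8.00 min); all but coupling partner at the start; coupling partner goes in evenly over 8.00 min, the run ends at 8.0 min; time 8.0 min

    coupling partner + intermediate A ⇌ intermediate B (K1 = 53 /M, k1 = 0.71 /M/s)
    substrate + coupling partner ⇌ target (K2 = 920 /M, k2 = 3.0 /M/s)
    substrate + coupling partner ⇌ intermediate A (K3 = 46 /M, k3 = 1.6 /M/s)
    capture agent + intermediate A → trapped intermediate (k4 = 1.1 /M/s)
    coupling partner + target → over-reaction product (k5 = 2.1 /M/s)
    2 coupling partner → homo dimer (k6 = 0.41 /M/s)

- where a step has two of a species, its rate is k times that concentration squared, and two are used at each turn
- the stated concentrations are those of everything mixed, before any reaction; amounts are the same in each set-up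
- the feed brings no volume worth counting
- run time (red): 8.0 min

1. the set-up with the highest amount of target at the outlet or at the end, in percent of the substrate put in ("none" if the first two lie within 2 percentage points) (amber / red / blue / ochre / none)
2. amount of target at the outlet or at the end, in percent of the substrate put in, amber
3. amount of target at the outlet or at the end, in percent of the substrate put in, red
4. amount of target at the outlet or at the end, in percent of the substrate put in, blue
5. amount of target at the outlet or at the end, in percent of the substrate put in, ochre

**Fast rungs.** Take blue, the closed flask, as charged. With coupling partner as charged, substrate has a half-life of 0.19 min by the forward step 2 alone, and target one of 0.28 min by step 5 alone, the attack of coupling partner; both are shorter than the run, so in blue the contest between making and over-reaction comes early. Substrate leaves by the forward steps 2 and 3, and with the returns set aside 65.2% of it goes to target. These losses and the loss of target are all first order in coupling partner, so its falling course cancels from their ratio, the selectivity factor, here 0.457. Share and factor together put the peak of target in blue at 33.8% of the substrate, with no clock needed.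

**Middle rungs.** In blue, with the other concentrations as charged, intermediate A has a half-life of 0.81 min by the forward step 1 alone, and the homo dimer takes coupling partner with a first half-life of 1.02 min by that step alone. Capture alone gives intermediate A a half-life of 3.5 min. This reckoning books intermediate A as lost, although step 3 can return it.

**Slowest rung.** At the start of blue, the pseudo-first-order constant of forward step 2 exceeds that of its return by a factor of 18, so early on the return is a small correction, and it can be reckoned apart. The return half-life of target, ln(2) times the equilibrium constant over the forward constant of step 2, is 3.54 min. The blue run is longer than this, so 20.9% of the peak stands at the end, which gives 7.06% of the substrate. That figure counts neither target formed again from returned substrate nor further loss by step 5. Red and ochre feed for the whole run, which is longer than the return half-life, so target made late in them stands for a shorter time, and both are reckoned above blue. The dimer half-life is shorter than the feed, so late substrate in red meets thinner coupling partner. Amber is not reckoned here, and among the closed and fed flasks the pick is ochre.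

**The forecast.** The forecast, unlike this reckoning, chose blue, with 17% for amber, 25% for red, 38% for blue and 26% for ochre, holding that in the batch flask coupling partner dies away, which “leaves target largely protected”.

**The result.** The simulation gives 17.3% for amber, 15.3% for red, 12.8% for blue and 21.2% for ochre, so ochre stands highest, and blue lies above the reckoned 7.06%. The amber tank holds coupling partner at 0.00308 M. Target in amber therefore leaves by the outlet at 0.125 /min on average, by step 5 at 0.388 /min, and by return, from the return half-life, at 0.196 /min. The outlet thus takes 17.6% of the target formed in amber.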